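(All constants are invented; the run is a simulation.)

How much of the substrate stands as target, counted in both phases, at the end of the run, and which change adds most?

    reagent in the reaction phase ⇌ dormant form (K1 = 0.47, k1 = 0.073 s⁻¹)
    target ⇌ product in the second phase, rate k2*([target] - [product in the second phase]/K2) per volume of the first phase (K2 = 2.0, k2 = 0.43 s⁻¹)
    reagent in the reaction phase + target → over-reaction product (k3 = 0.046 M⁻¹ s⁻¹)
    substrate + reagent in the reaction phase → target (k4 = 0.015 M⁻¹ s⁻¹)
    reagent in the reaction phase ⇌ reagent in the second phase, rate k5*([reagent in the reaction phase] - [reagent in the second phase]/K5) per volume of the first phase (K5 = 0.59, k5 = 0.0044 s⁻¹)
    target → decomposed product (k6 = 0.024 s⁻¹)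
    substrate + target → side product (k7 = 0.0012 M⁻¹ s⁻¹)

substrate 2.0 M; reagent in the second phase 0.800 equiv; time 3.0 min; volume of the second phase over the first 2.0

- percentages count the substrate that a species holds: one side product counts as two
- target is meant together with its product in the second phase
- in the second phase: reagent in the second phase, product in the second phase; everything else is in the first
- charges count per volume of the first phase; a concentration in a rate is the amount of a species over the volume of its own phase; every rate counts per litre of the first phase
- run time (flask): 3.0 min

1. target and product in the second phase together at 3.0 min, in percent of the substrate charged
2. the change that raises the amount of target and product in the second phase together at 3.0 min, in percent of the substrate charged most ("none" if none brings more than 2 percentage points) (ash / birch / cedar / none)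
3. amount of target and product in the second phase together at 3.0 min, in percent of the substrate charged, after ash

- ash: doubling the transfer coefficient of step 5, all else as stated
- birch: doubling the amount of reagent in the second phase, all else as stated
- cedar: doubling the transfer coefficient of step 2, all else as stated

The reagent is charged in less than the substrate, which makes it the limiting reagent and caps target at 80.0%, so you start from its balance. It begins in the second phase at 0.800 M, and while the reaction phase holds none of it, a fraction 0.224 min⁻¹ crosses. Over 3.0 min that would move 48.9% of it.

But crossing runs both ways. Reagent in the reaction phase returns at 0.264 min⁻¹ and meets the substrate at the pseudo-first-order rate 1.80 min⁻¹, which is faster, so most of it stays. Multiplying by that share gives the drain constant, the fraction of reagent in the second phase that leaves for good per unit time: 0.195 min⁻¹, with substrate held at its charge.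

Yet crossed is not converted. Reagent in the reaction phase relaxes with the dormant form in 0.0506 min, shorter than the pool's turnover time 0.712 min. Taking that as a delay, target made comes to 28.8%.

Some of it is lost on the way. At partition 20.0% of target sits in the first phase, and there it decomposes, meets substrate and meets reagent, which you take at mid-run, with the reagent in the second phase run down by the drain, near 0.129 M. That gives a loss constant of 0.388 min⁻¹. With a mean age of half the run, your estimate is 16.1%.

Cedar leaves this reckoning unchanged, since the share comes from partition and volumes. Ash raises the drain to 0.346 min⁻¹, which gives 23.9%. Birch keeps the drain and doubles what it acts on, so the pick is birch.

The forecast gives 16%, birch and 22% after ash, judging that “birch should edge out ash”.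

The simulation gives 15.2%, with birch best at 9.4 percentage points against 4.9 points for ash and 0.21 points for cedar, and 20.1% after ash. The drain constant leaves 55.7% of the reagent in the second phase at the end of this flask, where the reading is 55.2% of its charge. In the neighbour flask read at 12 min, it leaves 9.63%, and the reading is 11.7%. Part of what keeps this flask's yield at 15.2% is two things acting together: the way back from the dormant form to reagent in the reaction phase, without which the run gives 6.04%, and the reading at 3.0 min, since ten times as long gives 0.873%.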